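## Retrosynthetic overview

Eudesmane numbering is used: ring A = C1–C5 + C10, ring B = C5–C10, C14 = CH3 on C10, C15 = CH2O on C4, C11/C12/C13 = acrylic acid unit on C7.

1. Target ⇒ (Z)-p-coumaric acid + the C15 allylic alcohol (Mitsunobu), with C12 held as a 4-methoxybenzyl ester. C12 ⇒ CO on the C11 enol triflate of a 7β-acetyl group. C15–OH ⇒ a C4 methyl ester.
2. Feature used: ring B is branched only at C7 (bearing C11) and at the quaternary C10 (bearing C14), and shares the C5–C10 bond with ring A, which already holds the C3=C4 alkene. With C11 as a ketone and C6=C7 unsaturated, ring B is the [4+2] adduct of the 2-acetyl diene C5=C6–C7(C11=O)=C8 and the isopropenyl unit C9=C10(C14); C1–C4 of ring A is the tether.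
3. Rings A and B are closed together (C8–C9 and C5–C10) in one inverse-electron-demand intramolecular Diels–Alder reaction of an acyclic tetraene, which sets C5 and C10. C7 follows by conjugate reduction and equilibration.
4. Tetraene ⇒ 4-methylpent-4-enal + methyl acrylate (Morita–Baylis–Hillman, SN2′ bromination, Michaelis–Arbuzov) and 2-(2-methyl-1,3-dioxolan-2-yl)acrolein (Horner–Wadsworth–Emmons).

Key step: step 9

## Route

Step 1
Reactants: 1 ethyl 4-methylpent-4-enoate
Product: 2 4-methylpent-4-enal
Conditions: i-Bu2AlH (1.05 equiv), CH2Cl2, −78 °C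
Reagents that add atoms: none
Why: Partial hydride reduction of an ester, which stops at the aluminium hemiacetal at −78 °C and gives the aldehyde on work-up; no stereocentre is formed.

Step 2
Reactants: 2 4-methylpent-4-enal; 3 methyl acrylate
Product: 4 methyl 3-hydroxy-6-methyl-2-methylidenehept-6-enoate (racemic)
Conditions: DABCO (0.5 equiv), MeOH, rt
Reagents that add atoms: none
Why: Morita–Baylis–Hillman reaction (amine-catalysed addition of the acrylate α-carbon to the aldehyde); the carbinol centre is left racemic because step 3 erases it.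

Step 3
Reactants: 4 methyl 3-hydroxy-6-methyl-2-methylidenehept-6-enoate
Product: 5 methyl (2Z)-2-(bromomethyl)-6-methylhepta-2,6-dienoate
Conditions: NBS, Me2S, CH2Cl2, 0 °C → rt
Reagents that add atoms: N-bromosuccinimide, O=C1CCC(=O)N1Br
Why: SN2′ allylic substitution: the hydroxyl is activated as an alkoxysulfonium ion and bromide attacks the acrylate CH2, which should give the conjugated alkene with the chain trans to the ester, as is usual for Morita–Baylis–Hillman alcohols.

Step 4
Reactants: 5 methyl (2Z)-2-(bromomethyl)-6-methylhepta-2,6-dienoate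
Product: 6 methyl (2Z)-2-[(diethoxyphosphoryl)methyl]-6-methylhepta-2,6-dienoate
Conditions: P(OEt)3, neat, 90 °C
Reagents that add atoms: triethyl phosphite, CCOP(OCC)OCC
Why: Michaelis–Arbuzov reaction of a primary allylic bromide (SN2 at CH2Br, then dealkylation by bromide), which leaves the alkene geometry untouched.

Step 5
Reactants: 7 ethyl (2-methyl-1,3-dioxolan-2-yl)acetate
Product: 8 (2-methyl-1,3-dioxolan-2-yl)acetaldehyde
Conditions: i-Bu2AlH (1.05 equiv), CH2Cl2, −78 °C
Reagents that add atoms: none
Why: Partial hydride reduction of the ester to the aldehyde; the ketal is inert to the hydride.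

Step 6
Reactants: 8 (2-methyl-1,3-dioxolan-2-yl)acetaldehyde
Product: 9 2-(2-methyl-1,3-dioxolan-2-yl)prop-2-enal
Conditions: aq. CH2O, pyrrolidine (10 mol %), EtCO2H (10 mol %), i-PrOH, 45 °C
Reagents that add atoms: formaldehyde, C=O
Why: Amine-catalysed α-methylenation of an aldehyde (Mannich condensation through the enamine, then elimination of the amine).

Step 7
Reactants: 6 methyl (2Z)-2-[(diethoxyphosphoryl)methyl]-6-methylhepta-2,6-dienoate; 9 2-(2-methyl-1,3-dioxolan-2-yl)prop-2-enal
Product: 11 methyl (2E)-6-methyl-2-[(1E)-3-(2-methyl-1,3-dioxolan-2-yl)buta-1,3-dien-1-yl]hepta-2,6-dienoate, via sodium phosphonate carbanion 10 (not isolated)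
Conditions: NaH, THF, 0 °C; then 9, −78 → 0 °C
Reagents that add atoms: none
Why: Horner–Wadsworth–Emmons olefination: the allylic phosphonate anion adds 1,2 to the enal at its phosphorus-bearing carbon and syn-elimination of phosphate should give the (E)-C5=C6 bond, while the trisubstituted C3=C4 bond keeps its more stable geometry with the chain trans to the ester.

Step 8
Reactants: 11 methyl (2E)-6-methyl-2-[(1E)-3-(2-methyl-1,3-dioxolan-2-yl)buta-1,3-dien-1-yl]hepta-2,6-dienoate
Product: 12 methyl (2E)-6-methyl-2-[(1E)-3-methylidene-4-oxopent-1-en-1-yl]hepta-2,6-dienoate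
Conditions: PPTS (cat.), acetone–H2O, rt; used at once in dilute solution
Reagents that add atoms: water, O
Why: Acid-catalysed hydrolysis of an allylic ketal, which unmasks the 2-acetyl diene only at this point because such dienes dimerise by Diels–Alder reaction on standing.

Step 9
Reactants: 12 methyl (2E)-6-methyl-2-[(1E)-3-methylidene-4-oxopent-1-en-1-yl]hepta-2,6-dienoate
Product: 13 methyl (4aR,8aR)-7-acetyl-4a-methyl-3,4,4a,5,6,8a-hexahydronaphthalene-1-carboxylate (trans-fused; 5α-H and 10β-CH3 in eudesmane numbering)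
Conditions: the appropriate enantiomer of 1-(o-tolyl)-3,3-diphenyl-tetrahydropyrrolo[1,2-c][1,3,2]oxazaborole·HNTf2 (20 mol %, made in situ from α,α-diphenylprolinol, (o-TolBO)3 and HNTf2), CH2Cl2 (0.01 M), −78 → −40 °C
Reagents that add atoms: none
Why: Proposed new method: the boron Lewis acid binds the acetyl oxygen and lowers the LUMO of the 2-acyl diene C5=C6–C7(C11=O)=C8, so that the nucleophilic CH2 end of the isopropenyl group (C9) bonds to the enone β-carbon C8 while C5, the vinylogous α-position, captures the developing tertiary centre C10, a concerted but strongly asynchronous inverse-electron-demand intramolecular Diels–Alder reaction that is electronically matched at both new bonds. The closest known reaction types are the thermal and Lewis-acid-promoted inverse-demand [4+2] cycloadditions of 2-acyl- and 2-alkoxycarbonyl-1,3-dienes with unactivated alkenes and the oxazaborolidinium-catalysed enantioselective Diels–Alder reactions of α,β-unsaturated ketones; catalysis of a diene-bound ketone in this way is the new element. Ring B is closed as the six-membered [4π+2π] ring through C8–C9 and C5–C10, and ring A is closed by the same C5–C10 bond in the fused type 1 mode over the four-atom tether C1–C4, which the C3=C4 bond holds in a half-chair with C2 cis to the diene. C5 and C10 are created together: suprafacial addition to the (E)-C5=C6 bond with the C14 methyl endo and the tether exo should give the trans-fused 5α-H/10β-CH3 pair (the chair-like closure that also turns (E,E)-germacradienyl cations into trans-eudesmanes), and the aryl group of the catalyst, which shields one face of the coplanar boron-bound enone–diene, decides the absolute configuration, with the catalyst enantiomer that gives the (4aR,8aR) adduct chosen by trial. The step needs regio-, trans/cis- and enantiocontrol and must outrun dimerisation: only the C5–C10/C8–C9 pairing is geometrically possible for this tether, the small endo methyl and the flat ester-bearing tether favour trans fusion, and −78 °C at 0.01 M keeps the uncatalysed and bimolecular pathways slow.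

Step 10
Reactants: 13 methyl (4aR,8aR)-7-acetyl-4a-methyl-3,4,4a,5,6,8a-hexahydronaphthalene-1-carboxylate
Product: 15 methyl (4aR,7R,8aR)-7-acetyl-4a-methyl-3,4,4a,5,6,7,8,8a-octahydronaphthalene-1-carboxylate (7β-acetyl), via 7-epimeric ketone 14 (not isolated)
Conditions: [(Ph3P)CuH]6 (0.35 equiv), H2O (2 equiv), PhMe, rt; then K2CO3, MeOH, rt
Reagents that add atoms: none
Why: Copper hydride conjugate reduction, in which the enone should accept hydride at C6 much faster than the less electrophilic Δ3 enoate; C7 is then set under thermodynamic control by base-mediated enolisation, which places the acetyl group equatorial (7β, cis to the angular methyl) on the chair of ring B.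

Step 11
Reactants: 15 methyl (4aR,7R,8aR)-7-acetyl-4a-methyl-3,4,4a,5,6,7,8,8a-octahydronaphthalene-1-carboxylate
Product: 17 methyl (4aR,7R,8aR)-4a-methyl-7-{1-[(trifluoromethanesulfonyl)oxy]ethenyl}-3,4,4a,5,6,7,8,8a-octahydronaphthalene-1-carboxylate, via potassium enolate 16 (not isolated)
Conditions: KN(SiMe3)2 (1.05 equiv), THF, −78 °C; then PhNTf2, −78 → 0 °C
Reagents that add atoms: N-phenylbis(trifluoromethanesulfonimide), O=S(=O)(N(c1ccccc1)S(=O)(=O)C(F)(F)F)C(F)(F)F
Why: Enol triflate formation: kinetic deprotonation of the methyl ketone occurs at the unhindered CH3 (faster than at C7–H or the γ-position of the enoate) and O-sulfonylation gives the terminal 1-substituted vinyl triflate without touching C7.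

Step 12
Reactants: 17 methyl (4aR,7R,8aR)-4a-methyl-7-{1-[(trifluoromethanesulfonyl)oxy]ethenyl}-3,4,4a,5,6,7,8,8a-octahydronaphthalene-1-carboxylate
Product: 18 1-[(2R,4aR,8aR)-8-(hydroxymethyl)-4a-methyl-1,2,3,4,4a,5,6,8a-octahydronaphthalen-2-yl]ethenyl trifluoromethanesulfonate
Conditions: i-Bu2AlH (2.5 equiv), CH2Cl2, −78 °C
Reagents that add atoms: none
Why: 1,2-Hydride reduction of the α,β-unsaturated ester to the allylic alcohol; it is done at this stage because the ketone is already masked as the vinyl triflate, which is inert to the hydride, and the second ester is not yet present.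

Step 13
Reactants: 18 1-[(2R,4aR,8aR)-8-(hydroxymethyl)-4a-methyl-1,2,3,4,4a,5,6,8a-octahydronaphthalen-2-yl]ethenyl trifluoromethanesulfonate
Product: 19 4-methoxybenzyl 2-[(2R,4aR,8aR)-8-(hydroxymethyl)-4a-methyl-1,2,3,4,4a,5,6,8a-octahydronaphthalen-2-yl]prop-2-enoate
Conditions: Pd(OAc)2 (5 mol %), 1,3-bis(diphenylphosphino)propane (5 mol %), CO (1 atm), 4-MeOC6H4CH2OH (5 equiv), Et3N, DMF, 60 °C
Reagents that add atoms: carbon monoxide, [C-]#[O+]; 4-methoxybenzyl alcohol, COc1ccc(CO)cc1
Why: Palladium-catalysed alkoxycarbonylation of a vinyl triflate (oxidative addition to zerovalent palladium, CO insertion, alcoholysis of the acyl complex), with the excess benzylic alcohol outcompeting the substrate hydroxyl.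

Step 14
Reactants: 20 4-(tert-butyldimethylsilyloxy)benzaldehyde; 21 methyl 2-[bis(2,2,2-trifluoroethoxy)phosphoryl]acetate
Product: 23 methyl (2Z)-3-[4-(tert-butyldimethylsilyloxy)phenyl]prop-2-enoate, via potassium phosphonate carbanion 22 (not isolated)
Conditions: KN(SiMe3)2, 18-crown-6, THF, −78 °C; then 20
Reagents that add atoms: none
Why: Still–Gennari olefination: the electron-poor trifluoroethyl phosphonate eliminates fast and irreversibly from the kinetically formed oxaphosphetane, which should give the (Z)-alkene.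

Step 15
Reactants: 23 methyl (2Z)-3-[4-(tert-butyldimethylsilyloxy)phenyl]prop-2-enoate
Product: 24 (2Z)-3-(4-hydroxyphenyl)prop-2-enoic acid
Conditions: LiOH, THF–MeOH–H2O, rt, dark; then 1 M HCl, 0 °C
Reagents that add atoms: lithium hydroxide, [Li+].[OH-]
Why: Saponification, with cleavage of the aryl silyl ether by hydroxide in the same operation; exclusion of light and heat should preserve the Z geometry.

Step 16
Reactants: 19 4-methoxybenzyl 2-[(2R,4aR,8aR)-8-(hydroxymethyl)-4a-methyl-1,2,3,4,4a,5,6,8a-octahydronaphthalen-2-yl]prop-2-enoate; 24 (2Z)-3-(4-hydroxyphenyl)prop-2-enoic acid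
Product: 25 4-methoxybenzyl 2-[(2R,4aR,8aR)-8-({[(2Z)-3-(4-hydroxyphenyl)prop-2-enoyl]oxy}methyl)-4a-methyl-1,2,3,4,4a,5,6,8a-octahydronaphthalen-2-yl]prop-2-enoate
Conditions: PPh3, i-PrO2CN=NCO2i-Pr, THF, 0 °C, dark
Reagents that add atoms: none
Why: Mitsunobu esterification: the primary allylic alcohol is activated as its alkoxyphosphonium ion and displaced SN2 by the carboxylate, which is far more acidic than the phenol; the acyl group is never activated, so the Z alkene should persist.

Step 17
Reactants: 25 4-methoxybenzyl 2-[(2R,4aR,8aR)-8-({[(2Z)-3-(4-hydroxyphenyl)prop-2-enoyl]oxy}methyl)-4a-methyl-1,2,3,4,4a,5,6,8a-octahydronaphthalen-2-yl]prop-2-enoate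
Product: 26 2-[(2R,4aR,8aR)-8-({[(2Z)-3-(4-hydroxyphenyl)prop-2-enoyl]oxy}methyl)-4a-methyl-1,2,3,4,4a,5,6,8a-octahydronaphthalen-2-yl]prop-2-enoic acid (CNP0183482.1; 5R,7R,10R in eudesmane numbering)
Conditions: TFA (10 vol %), anisole, CH2Cl2, 0 °C
Reagents that add atoms: none
Why: Acidolysis of the 4-methoxybenzyl ester through the stabilised benzylic cation, which anisole traps; the brief cold treatment should leave the allylic coumarate, the Z alkene and the α-methylene acid intact.

## Compound list

1 | ethyl 4-methylpent-4-enoate | CCOC(=O)CCC(C)=C | starting material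
2 | 4-methylpent-4-enal | O=CCCC(C)=C | intermediate
3 | methyl acrylate | C=CC(=O)OC | starting material
4 | methyl 3-hydroxy-6-methyl-2-methylidenehept-6-enoate (racemic) | C=C(C)CCC(O)C(=C)C(=O)OC | intermediate
5 | methyl (2Z)-2-(bromomethyl)-6-methylhepta-2,6-dienoate | C=C(C)CC/C=C(/C(=O)OC)CBr | intermediate
6 | methyl (2Z)-2-[(diethoxyphosphoryl)methyl]-6-methylhepta-2,6-dienoate | C=C(C)CC/C=C(/C(=O)OC)CP(=O)(OCC)OCC | intermediate
7 | ethyl (2-methyl-1,3-dioxolan-2-yl)acetate | CCOC(=O)CC1(C)OCCO1 | starting material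
8 | (2-methyl-1,3-dioxolan-2-yl)acetaldehyde | O=CCC1(C)OCCO1 | intermediate
9 | 2-(2-methyl-1,3-dioxolan-2-yl)prop-2-enal | C=C(C=O)C1(C)OCCO1 | intermediate
10 | sodium salt of the phosphonate carbanion of 6 | [Na+].C=C(C)CC/C=C(/C(=O)OC)[CH-]P(=O)(OCC)OCC | intermediate
11 | methyl (2E)-6-methyl-2-[(1E)-3-(2-methyl-1,3-dioxolan-2-yl)buta-1,3-dien-1-yl]hepta-2,6-dienoate | C=C(C)CC/C=C(/C(=O)OC)\C=C\C(=C)C1(C)OCCO1 | intermediate
12 | methyl (2E)-6-methyl-2-[(1E)-3-methylidene-4-oxopent-1-en-1-yl]hepta-2,6-dienoate | C=C(C)CC/C=C(/C(=O)OC)\C=C\C(=C)C(C)=O | intermediate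
13 | methyl (4aR,8aR)-7-acetyl-4a-methyl-3,4,4a,5,6,8a-hexahydronaphthalene-1-carboxylate | CC(=O)C=1CC[C@@]2(C)CCC=C(C(=O)OC)[C@@H]2C=1 | intermediate
14 | methyl (4aR,7S,8aR)-7-acetyl-4a-methyl-3,4,4a,5,6,7,8,8a-octahydronaphthalene-1-carboxylate (7α-acetyl epimer) | CC(=O)[C@H]1CC[C@@]2(C)CCC=C(C(=O)OC)[C@@H]2C1 | intermediate
15 | methyl (4aR,7R,8aR)-7-acetyl-4a-methyl-3,4,4a,5,6,7,8,8a-octahydronaphthalene-1-carboxylate (7β-acetyl) | CC(=O)[C@@H]1CC[C@@]2(C)CCC=C(C(=O)OC)[C@@H]2C1 | intermediate
16 | potassium enolate of 15 (terminal, at the acetyl CH3) | [K+].C=C([O-])[C@@H]1CC[C@@]2(C)CCC=C(C(=O)OC)[C@@H]2C1 | intermediate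
17 | methyl (4aR,7R,8aR)-4a-methyl-7-{1-[(trifluoromethanesulfonyl)oxy]ethenyl}-3,4,4a,5,6,7,8,8a-octahydronaphthalene-1-carboxylate | C=C(OS(=O)(=O)C(F)(F)F)[C@@H]1CC[C@@]2(C)CCC=C(C(=O)OC)[C@@H]2C1 | intermediate
18 | 1-[(2R,4aR,8aR)-8-(hydroxymethyl)-4a-methyl-1,2,3,4,4a,5,6,8a-octahydronaphthalen-2-yl]ethenyl trifluoromethanesulfonate | C=C(OS(=O)(=O)C(F)(F)F)[C@@H]1CC[C@@]2(C)CCC=C(CO)[C@@H]2C1 | intermediate
19 | 4-methoxybenzyl 2-[(2R,4aR,8aR)-8-(hydroxymethyl)-4a-methyl-1,2,3,4,4a,5,6,8a-octahydronaphthalen-2-yl]prop-2-enoate | C=C(C(=O)OCc1ccc(OC)cc1)[C@@H]1CC[C@@]2(C)CCC=C(CO)[C@@H]2C1 | intermediate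
20 | 4-(tert-butyldimethylsilyloxy)benzaldehyde | O=Cc1ccc(O[Si](C)(C)C(C)(C)C)cc1 | starting material
21 | methyl 2-[bis(2,2,2-trifluoroethoxy)phosphoryl]acetate | COC(=O)CP(=O)(OCC(F)(F)F)OCC(F)(F)F | starting material
22 | potassium salt of the phosphonate carbanion of 21 | [K+].COC(=O)[CH-]P(=O)(OCC(F)(F)F)OCC(F)(F)F | intermediate
23 | methyl (2Z)-3-[4-(tert-butyldimethylsilyloxy)phenyl]prop-2-enoate | COC(=O)/C=C\c1ccc(O[Si](C)(C)C(C)(C)C)cc1 | intermediate
24 | (2Z)-3-(4-hydroxyphenyl)prop-2-enoic acid | OC(=O)/C=C\c1ccc(O)cc1 | intermediate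
25 | 4-methoxybenzyl 2-[(2R,4aR,8aR)-8-({[(2Z)-3-(4-hydroxyphenyl)prop-2-enoyl]oxy}methyl)-4a-methyl-1,2,3,4,4a,5,6,8a-octahydronaphthalen-2-yl]prop-2-enoate | C=C(C(=O)OCc1ccc(OC)cc1)[C@@H]1CC[C@@]2(C)CCC=C(COC(=O)/C=C\c3ccc(O)cc3)[C@@H]2C1 | intermediate
26 | 2-[(2R,4aR,8aR)-8-({[(2Z)-3-(4-hydroxyphenyl)prop-2-enoyl]oxy}methyl)-4a-methyl-1,2,3,4,4a,5,6,8a-octahydronaphthalen-2-yl]prop-2-enoic acid | C=C(C(=O)O)[C@@H]1CC[C@@]2(C)CCC=C(COC(=O)/C=C\c3ccc(O)cc3)[C@@H]2C1 | target

## Step count and risks

Total step count: 17.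
Longest linear sequence: 13 steps (1 → 2 → 4 → 5 → 6 → 11 → 12 → 13 → 15 → 17 → 18 → 19 → 25 → 26; steps 1–4, 7–13, 16, 17).

Steps most likely to fail:

1. Step 9 (proposed new method). What may go wrong: insufficient enantiofacial discrimination by a Lewis acid bound to a ketone that sits on the diene, a competing uncatalysed cycloaddition, partial cis ring fusion, and bimolecular Diels–Alder dimerisation of the acyl diene. Fallback with known chemistry: setting out from 12, the cycloaddition is run without catalyst as a thermal inverse-demand intramolecular Diels–Alder reaction (PhMe, 0.005 M, 2,6-di-tert-butyl-4-methylphenol, 90 °C). This gives the trans-fused adduct as a racemate, that is 13 together with its enantiomer, methyl (4aS,8aS)-7-acetyl-4a-methyl-3,4,4a,5,6,8a-hexahydronaphthalene-1-carboxylate F1. The two are separated by preparative chromatography on a cellulose tris(3,5-dimethylphenylcarbamate) stationary phase, and the route is rejoined at 13. Absolute configuration is then secured by resolution instead of catalyst control, at the cost of half the material.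

2. Step 10. What may go wrong: loss of chemoselectivity (hydride addition to the Δ3 enoate or 1,2-reduction of the ketone) and incomplete equilibration at C7. Fallback: setting out from 13, a rhodium-catalysed 1,4-hydrosilylation (RhCl(PPh3)3, Et3SiH, PhMe, 50 °C), to which enoates are inert, gives the silyl enol ether methyl (4aR,8aR)-4a-methyl-7-[1-(triethylsilyloxy)ethylidene]-3,4,4a,5,6,7,8,8a-octahydronaphthalene-1-carboxylate F2 as a mixture of geometric isomers. Methanolysis with K2CO3 in MeOH releases the ketone and equilibrates C7, and the route is rejoined at 15.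

3. Step 16. What may go wrong: erosion of the Z geometry through reversible conjugate addition of the phosphine or stray light, O-alkylation of the free phenol, and SN2′ attack. Fallback: setting out from 19, the alcohol is converted with CBr4 and PPh3 (Appel reaction, CH2Cl2, 0 °C) into the allylic bromide 4-methoxybenzyl 2-[(2R,4aR,8aR)-8-(bromomethyl)-4a-methyl-1,2,3,4,4a,5,6,8a-octahydronaphthalen-2-yl]prop-2-enoate F3. This is then alkylated by the caesium carboxylate of 24 (CsHCO3, one equivalent, DMF, 0 °C, dark) in an SN2 reaction that involves no phosphine and does not deprotonate the phenol, and the route is rejoined at 25.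

Further compounds
F1 | step 9 | methyl (4aS,8aS)-7-acetyl-4a-methyl-3,4,4a,5,6,8a-hexahydronaphthalene-1-carboxylate (enantiomer of 13) | CC(=O)C=1CC[C@]2(C)CCC=C(C(=O)OC)[C@H]2C=1
F2 | step 10 | methyl (4aR,8aR)-4a-methyl-7-[1-(triethylsilyloxy)ethylidene]-3,4,4a,5,6,7,8,8a-octahydronaphthalene-1-carboxylate (mixture of enol ether isomers) | CC(O[Si](CC)(CC)CC)=C1CC[C@@]2(C)CCC=C(C(=O)OC)[C@@H]2C1
F3 | step 16 | 4-methoxybenzyl 2-[(2R,4aR,8aR)-8-(bromomethyl)-4a-methyl-1,2,3,4,4a,5,6,8a-octahydronaphthalen-2-yl]prop-2-enoate | C=C(C(=O)OCc1ccc(OC)cc1)[C@@H]1CC[C@@]2(C)CCC=C(CBr)[C@@H]2C1
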